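**Assumptions**
- The target is the natural (2S)-flavanone, with the 2-phenyl stereocentre drawn as [C@@H].
- Compounds 1, 2, 9, 10 and 14 are purchasable.
- In step 8, C-alkylation occurs at C3′ (next to the free OH) rather than C5′ (between two OBn groups). I assume this is at least 4:1 and that the minor isomer is separable.

**Retrosynthesis**
1. The target comes from global hydrogenolysis of a per-O-benzyl (2S)-flavanone.
2. The flavanone ring and its C2 stereocentre are made last, by a catalyst-controlled oxa-Michael cyclisation of a fully built 2′-hydroxychalcone. The 6′-OH is capped as OBn so that ring closure occurs only through the OH next to the short arm, which fixes the C8/C6 assignment.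
3. The chalcone comes from Claisen–Schmidt condensation of benzaldehyde with an acetophenone carrying both arms. The arms are added one after the other, short arm at C3′ and long arm at C5′, by Friedel–Crafts benzylation of 2′-hydroxy-4′,6′-bis(benzyloxy)acetophenone.
4. The arms are o/p-hydroxybenzyl oligomers built by repeated aryllithium + aldehyde addition and ionic deoxygenation, then ended with ArLi + HCHO to give the benzylic alcohols.
5. Ring-forming order: arm arene chains, then the two ring-A alkylations, then the pyranone ring and stereocentre.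

**Route**

**Step 1**
Reactants: 1 (1-(benzyloxy)-2-bromobenzene); 2 (4-(benzyloxy)-3-bromobenzaldehyde)
Product: 3, (3-bromo-4-(benzyloxy)phenyl)(2-(benzyloxy)phenyl)methanol (racemic carbinol)
Conditions: n-BuLi, THF, –78 °C; then 2, –78 °C to rt; NH4Cl
Reagents that add atoms: none (Li/Br exchange, then addition of the ArLi to the CHO of 2)
Why: Li/Br exchange gives 2-benzyloxyphenyllithium, stable at –78 °C, which adds to the aldehyde much faster than it exchanges the aldehyde's ArBr. This is a nucleophilic addition, and the carbinol stereocentre is destroyed in step 2.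

**Step 2**
Reactants: 3
Product: 4, 1-(benzyloxy)-2-bromo-4-[2-(benzyloxy)benzyl]benzene
Conditions: Et3SiH, BF3·OEt2, CH2Cl2, –78 to 0 °C
Reagents that add atoms: none (the silane supplies H only)
Why: This is ionic deoxygenation of a diarylcarbinol. The cation is stabilised by the p-OBn and o-OBn groups, and ArBr and ArOBn survive at ≤0 °C.

**Step 3**
Reactants: 4
Product: 5, [2-(benzyloxy)-5-(2-(benzyloxy)benzyl)phenyl]methanol (short arm, "E8")
Conditions: n-BuLi, THF, –78 °C; then monomeric HCHO (cracked paraformaldehyde), –78 °C to rt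
Reagents that add atoms: formaldehyde, C=O
Why: Li/Br exchange followed by hydroxymethylation gives the benzylic alcohol directly. The OBn group is ortho to the new CH2OH and the CH2Ar is para to the OBn, matching the target's ortho-in/para-out connectivity.

**Step 4**
Reactants: 4; 2
Product: 6, (3-bromo-4-(benzyloxy)phenyl)[2-(benzyloxy)-5-(2-(benzyloxy)benzyl)phenyl]methanol (racemic)
Conditions: n-BuLi, THF, –78 °C; then 2, –78 °C to rt
Reagents that add atoms: none
Why: This is the same addition as step 1 and adds the next phenol unit. The aryllithium (from 4) is ortho to OBn, so the new CH2 joins M2's ortho carbon to M1's para carbon as required.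

**Step 5**
Reactants: 6
Product: 7, 1-(benzyloxy)-2-bromo-4-{[2-(benzyloxy)-5-(2-(benzyloxy)benzyl)phenyl]methyl}benzene
Conditions: Et3SiH, BF3·OEt2, CH2Cl2, –78 to 0 °C
Reagents that add atoms: none
Why: Ionic deoxygenation as in step 2. The same conditions are used for a diarylmethane next to an aryl bromide in industrial diarylmethane syntheses.

**Step 6**
Reactants: 7
Product: 8, benzylic alcohol "E6": [2-(benzyloxy)-5-({2-(benzyloxy)-5-[2-(benzyloxy)benzyl]phenyl}methyl)phenyl]methanol
Conditions: n-BuLi, THF, –78 °C; then monomeric HCHO, –78 °C to rt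
Reagents that add atoms: formaldehyde, C=O
Why: This is the same hydroxymethylation as step 3 and completes the three-ring arm as a benzylic alcohol.

**Step 7**
Reactants: 9 (2′,4′,6′-trihydroxyacetophenone); 10 (benzyl bromide)
Product: 11, 2′-hydroxy-4′,6′-bis(benzyloxy)acetophenone
Conditions: BnBr (2.1 equiv), K2CO3, acetone, reflux
Reagents that add atoms: benzyl bromide, BrCc1ccccc1
Why: This is a Williamson etherification. The 2′-OH is chelated to the C=O and stays free, and the symmetry of 9 means there is no regiochemical ambiguity at this stage.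

**Step 8**
Reactants: 11 (2 equiv); 5 (1 equiv)
Product: 12, 2′-hydroxy-4′,6′-bis(benzyloxy)-3′-[2-(benzyloxy)-5-(2-(benzyloxy)benzyl)benzyl]acetophenone
Conditions: Bi(OTf)3 (5 mol%), MeNO2, 40 °C
Reagents that add atoms: none (alcohol 5 is the reactant; the catalyst is not retained)
Why: This is an acid-catalysed Friedel–Crafts benzylation via the o-alkoxybenzyl cation. C3′ is favoured because it lies beside the small OH rather than between two OBn groups, and excess 11 limits double alkylation. The short arm ends up adjacent to the future ring oxygen.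

**Step 9**
Reactants: 12; 8 (1.3 equiv)
Product: 13, the acetophenone carrying the short arm at C3′ and the long arm at C5′ (with 4′,6′-bis-OBn and 2′-OH)
Conditions: Bi(OTf)3 (5 mol%), MeNO2, 50 °C
Reagents that add atoms: none
Why: C5′ is the only free ring position, and it is strongly activated (para to OH, ortho to two OBn). It accepts the second benzyl cation from 8, so the regiochemistry is forced by the prior step.

**Step 10**
Reactants: 13; 14 (benzaldehyde)
Product: 15, (E)-2′-hydroxy-chalcone with 4′,6′-bis-OBn, the short arm at C3′ and the long arm at C5′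
Conditions: KOH (50% aq.), EtOH/THF, rt to 50 °C, 2–3 d
Reagents that add atoms: benzaldehyde, O=Cc1ccccc1
Why: This is a Claisen–Schmidt condensation, and all benzyl ethers are base-stable. Any racemic flavanone that forms is re-opened to the chalcone with KOH before chromatography of 15, so the substrate for step 11 is stereochemically clean.

**Step 11**
Reactants: 15
Product: 16, per-O-benzyl (2S)-flavanone
Conditions: 9-amino-9-deoxy-epi-quinine (20 mol%), TFA (40 mol%), PhMe, 30 °C, 4–5 d
Reagents that add atoms: none (isomerisation)
Why: Proposed new method: a catalyst-controlled intramolecular oxa-Michael addition of the only free phenol (2′-OH) to the enone, with the chiral ammonium/iminium pair blocking one enone face to set C2 as (S). The closest known reaction is cinchona primary-amine/acid (or bifunctional thiourea) cyclisation of simple 2′-hydroxychalcones to flavanones. Here the substrate is very hindered and electron-rich, and the quinine- or quinidine-derived catalyst is chosen to deliver (S). Because 4′-OBn and 6′-OBn are capped, cyclisation can only occur at the OH next to the short arm, so the short arm lands at C8.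

**Step 12**
Reactants: 16
Product: 17, Sarmentosumin D
Conditions: H2 (1 atm), 10% Pd/C, EtOAc/MeOH, rt
Reagents that add atoms: none (H2 supplies H only; toluene is lost)
Why: Hydrogenolysis removes all seven aryl benzyl ethers. The diarylmethane CH2 groups, the 4-ketone (chelated to 5-OH) and the C2 benzylic C–O bond survive these mild, neutral conditions. C2 is not epimerised, because no base or strong acid is used.

**Compound list**

| No. | Name | SMILES | Role |
|---|---|---|---|
| 1 | 1-(benzyloxy)-2-bromobenzene | Brc1ccccc1OCc1ccccc1 | starting material |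
| 2 | 4-(benzyloxy)-3-bromobenzaldehyde | O=Cc1ccc(OCc2ccccc2)c(Br)c1 | starting material |
| 3 | (3-bromo-4-(benzyloxy)phenyl)(2-(benzyloxy)phenyl)methanol (racemic) | OC(c1ccc(OCc2ccccc2)c(Br)c1)c1ccccc1OCc1ccccc1 | intermediate |
| 4 | 1-(benzyloxy)-2-bromo-4-[2-(benzyloxy)benzyl]benzene | Brc1cc(Cc2ccccc2OCc2ccccc2)ccc1OCc1ccccc1 | intermediate |
| 5 | [2-(benzyloxy)-5-(2-(benzyloxy)benzyl)phenyl]methanol | OCc1cc(Cc2ccccc2OCc2ccccc2)ccc1OCc1ccccc1 | intermediate |
| 6 | diaryl carbinol from 4 + 2 (racemic) | OC(c1ccc(OCc2ccccc2)c(Br)c1)c1cc(Cc2ccccc2OCc2ccccc2)ccc1OCc1ccccc1 | intermediate |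
| 7 | three-ring aryl bromide | Brc1cc(Cc2cc(Cc3ccccc3OCc3ccccc3)ccc2OCc2ccccc2)ccc1OCc1ccccc1 | intermediate |
| 8 | three-ring benzylic alcohol (long arm) | OCc1cc(Cc2cc(Cc3ccccc3OCc3ccccc3)ccc2OCc2ccccc2)ccc1OCc1ccccc1 | intermediate |
| 9 | 2′,4′,6′-trihydroxyacetophenone | CC(=O)c1c(O)cc(O)cc1O | starting material |
| 10 | benzyl bromide | BrCc1ccccc1 | starting material |
| 11 | 2′-hydroxy-4′,6′-bis(benzyloxy)acetophenone | CC(=O)c1c(O)cc(OCc2ccccc2)cc1OCc1ccccc1 | intermediate |
| 12 | 3′-(short arm) acetophenone | CC(=O)c1c(O)c(Cc2cc(Cc3ccccc3OCc3ccccc3)ccc2OCc2ccccc2)c(OCc2ccccc2)cc1OCc1ccccc1 | intermediate |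
| 13 | 3′-(short arm)-5′-(long arm) acetophenone | CC(=O)c1c(O)c(Cc2cc(Cc3ccccc3OCc3ccccc3)ccc2OCc2ccccc2)c(OCc2ccccc2)c(Cc2cc(Cc3cc(Cc4ccccc4OCc4ccccc4)ccc3OCc3ccccc3)ccc2OCc2ccccc2)c1OCc1ccccc1 | intermediate |
| 14 | benzaldehyde | O=Cc1ccccc1 | starting material |
| 15 | (E)-chalcone | O=C(/C=C/c1ccccc1)c1c(O)c(Cc2cc(Cc3ccccc3OCc3ccccc3)ccc2OCc2ccccc2)c(OCc2ccccc2)c(Cc2cc(Cc3cc(Cc4ccccc4OCc4ccccc4)ccc3OCc3ccccc3)ccc2OCc2ccccc2)c1OCc1ccccc1 | intermediate |
| 16 | per-O-benzyl (2S)-flavanone | O=C1C[C@@H](c2ccccc2)Oc2c(Cc3cc(Cc4ccccc4OCc4ccccc4)ccc3OCc3ccccc3)c(OCc3ccccc3)c(Cc3cc(Cc4cc(Cc5ccccc5OCc5ccccc5)ccc4OCc4ccccc4)ccc3OCc3ccccc3)c(OCc3ccccc3)c21 | intermediate |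
| 17 | Sarmentosumin D | O=C1C[C@@H](c2ccccc2)Oc2c(Cc3cc(Cc4ccccc4O)ccc3O)c(O)c(Cc3cc(Cc4cc(Cc5ccccc5O)ccc4O)ccc3O)c(O)c21 | target |

**Totals**
- Total steps: 12.
- Longest linear sequence: 9 steps (1, 2, 4, 5, 6, 9, 10, 11, 12).

**Three steps most likely to fail**
1. **Step 11 (asymmetric oxa-Michael).** The electron-rich, 2,6-disubstituted enone may give low conversion or low ee. Fallback: cyclise 15 to racemic 16 with NaOAc/EtOH at reflux, then resolve the enantiomers by preparative chiral SFC/HPLC at the per-benzyl stage. Alternatively, make the corresponding chromone and use Pd-catalysed asymmetric 1,4-addition of PhB(OH)2.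
2. **Step 8 (C3′ vs C5′ selectivity).** Fallback: reverse the order. Mono-alkylate symmetrical 9 with the free salicyl-alcohol (o-quinone methide) form of the short arm, then bis-benzylate the less hindered 4′-OH and 6′-OH with BnBr. This gives 12 by steric discrimination of the OH groups instead of discrimination of the C–H sites.
3. **Step 9 (hindered C5′ benzylation).** Fallback: brominate 12 at C5′ with NBS, then use Pd-PEPPSI-IPent Negishi coupling with the benzylzinc reagent made from the benzylic bromide of 8.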